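The readings are calculated for substances that don't exist; noise was put on by code.

A small charge of solid substrate can dissolve completely before the solution fills. Two chemists dispute how near saturation the red flask stands at 8.0 h.

common to all: solid substrate 20 mM
- red: solid reagent 0.95 equiv; the very flask that is asked about, followed so far
- grey: solid reagent 1.4 equiv; run made earlier
- flask: solid reagent 0.950 equiv; time 8.0 h

- red (time / min: target / %, dissolved substrate / %, solid substrate / %): 6.00: 1, 4, 96; 20.0: 0, 12, 85; 30.0: 3, 20, 84; 50.0: 2, 30, 71; 80.0: 3, 37, 61; 90.0: 3, 40, 61
- grey (time / h: target / %, dissolved substrate / %, solid substrate / %): 1.00: 0, 32, 70; 2.00: 5, 40, 51; 3.00: 9, 45, 42; 4.00: 13, 49, 36; 5.00: 14, 47, 32; 6.00: 21, 46, 28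

(readings scatter by 1.5 percentage points)

- target at 8.0 h, in percent of the solid substrate charged
- concentration of dissolved substrate in solution at 8.0 h, in percent of saturation

- solid substrate, solid reagent is a solid; its amount is given per volume of the solution
- at the start none of the solid substrate is in solution
- at the start none of the solid reagent is in solution
- dissolved substrate means what is dissolved; the solid is not counted in it

In the grey run, between 4.00 h and 6.00 h, solid substrate falls from 36% to 28% while dissolved substrate sags from 49% to 46%. The first chemist reads this as a shrinking solid dissolving ever more weakly, so the solution drops well below saturation.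

The second chemist, whose reckoning I take as mine, answers that the sag is 3 percentage points against a scatter of 1.5 points. Red's solid at 90.0 min, 61%, lies between grey's 70% and 51%, so he lends grey's rates to red, and grey's solid, carried on at its late fall, leaves about 20.0% at 8.0 h. Red dissolved 20% in its first 30.0 min, a pace of 0.400 h⁻¹ in fractions of the charge. Grey's target rose at 0.0400 h⁻¹ from 2.00 h to 6.00 h, which he takes as the pace of use. That first dissolving pace is ten times the use, so he takes the dissolved level as standing where dissolving matches use. If the pull is proportional to the distance from saturation, that distance is the use pace over the first dissolving pace: the shortfall from saturation, 10.0%. Red should stand near 90.0% of saturation.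

The forecast, with its “shrinking-surface correction”, sides with the first chemist: 77% of saturation (65% to 90%) and 26% of target (18% to 31%).

The red flask gives 89.4% of saturation and 23.5% of target.

    solid substrate ⇌ dissolved substrate, rate k1*(cs1 - [dissolved substrate]) while solid is left; crystals form when [dissolved substrate] > cs1 (solubility = 11.0 mM, k = 2.40 × 10⁻⁴ s⁻¹)
    dissolved substrate + partner → target (k = 0.00330 M⁻¹ s⁻¹)
    target ⇌ isomer of the product (K = 3.00, k = 3.50 × 10⁻⁵ s⁻¹)
    solid reagent ⇌ partner, rate k4*(cs4 - [partner]) while solid is left; crystals form when [partner] > cs4 (solubility = 9.30 mM, k = 3.70 × 10⁻⁴ s⁻¹)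

At 8.00 h the red flask makes dissolved substrate 1.00 times as fast as it uses it, with a dissolving constant of 0.864 h⁻¹ against a pseudo-first-order use constant of 0.102 h⁻¹, and its shortfall is 10.6% against the reckoned 10.0%. The neighbour flask with 12 mM of solid substrate is the first chemist's case: at 8.00 h its solid stands at 0%, and its dissolved substrate, 54.8% of that charge, falls short of saturation by 40.2%.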